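Everything rests on cutting ring C of this (3R)-isoflavan at C4–C4a and O1–C8a. That leaves ring A as an aryl iodide and the C4–C3–C2–O1 chain as an enantiopure γ-bromo alcohol. One palladium/norbornene (Catellani-type) annulation joins them. The bromide carbon is placed on the free C4a–H next to C8a–I, then the pendant hydroxyl closes onto C8a. The step exploits the adjacency of C4a and C8a in ring A and the C8 formyl carbon, masked as a dioxolane, which flanks C8a and forces norbornene out after one alkylation. C3 is set earlier by catalytic desymmetrising opening of an achiral 3-aryloxetane and is only carried through.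

Key step: step 9

Numbering: isoflavan numbering is used (O1, C2, C3, C4, C4a, C5–C8, C8a; ring B primed).
Assumption: the antipode of the squaramide catalyst that delivers the R bromohydrin is used. Its sense of induction is taken to follow that of simpler 3-aryloxetanes and is to be confirmed at compound 9.

Step 1
Reactants: 1 4-bromoresorcinol
Product: 2 1-bromo-2,4-bis(methoxymethoxy)benzene
Conditions: NaH (2.5 equiv), MOMCl (2.5 equiv), DMF, 0 °C to rt
Reagents that add atoms: chloromethyl methyl ether (MOMCl), COCCl
Why: Williamson-type O-alkylation of both phenoxides gives MOM acetals that survive base, organolithium and palladium chemistry and later direct the lithiation.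

Step 2
Reactants: 2 1-bromo-2,4-bis(methoxymethoxy)benzene; 3 3-bromooxetane
Product: 4 3-[2,4-bis(methoxymethoxy)phenyl]oxetane
Conditions: NiCl2(dme) (10 mol%), 4,4'-di-tert-butyl-2,2'-bipyridine (10 mol%), NaI (25 mol%), Zn dust (2 equiv), DMA, 60 °C
Reagents that add atoms: none
Why: Nickel-catalysed reductive cross-electrophile coupling pairs the aryl bromide with the oxetan-3-yl radical from 3, a pairing known for 3-halooxetanes, and no stereocentre arises because the 3-aryloxetane is achiral.

Step 3
Reactants: 4 3-[2,4-bis(methoxymethoxy)phenyl]oxetane; 5 prenyl bromide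
Product: 7 3-[2,4-bis(methoxymethoxy)-3-(3-methylbut-2-en-1-yl)phenyl]oxetane, via aryllithium 6 (not isolated)
Conditions: n-BuLi (1.2 equiv), THF, 0 °C; CuBr·SMe2 (10 mol%), then 5, −78 °C to rt
Reagents that add atoms: none
Why: Directed ortho-metalation takes place at C3', the position flanked by both OMOM groups, the oxetane is inert to n-BuLi without a Lewis acid, and copper-catalysed allylic substitution occurs at the unhindered CH2 end of prenyl bromide.

Step 4
Reactants: 7 3-[2,4-bis(methoxymethoxy)-3-(3-methylbut-2-en-1-yl)phenyl]oxetane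
Product: 9 (2R)-3-bromo-2-[2,4-bis(methoxymethoxy)-3-(3-methylbut-2-en-1-yl)phenyl]propan-1-ol, via silyl ether 8 (not isolated)
Conditions: Me3SiBr (1.2 equiv), chiral squaramide hydrogen-bond donor of the tert-leucine 2-arylpyrrolidine amide type (10 mol%), t-BuOMe, −80 °C; then MeOH, citric acid (cat.), 0 °C
Reagents that add atoms: bromotrimethylsilane, C[Si](C)(C)Br
Why: In this enantioselective desymmetrisation of a 3-substituted oxetane the chiral hydrogen-bond donor binds bromide and steers its SN2 attack to one of the two enantiotopic CH2 groups of the silylated oxetane, so strain release sets C3 as R, and mild methanolysis removes the silyl group without touching the MOM acetals.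

Step 5
Reactants: 10 1-iodo-3,5-dimethoxybenzene
Product: 12 2-iodo-4,6-dimethoxybenzaldehyde, via iminium salt 11 (not isolated)
Conditions: POCl3 (1.5 equiv), DMF, 0 to 90 °C; then ice-water
Reagents that add atoms: N,N-dimethylformamide, CN(C)C=O; water, O
Why: Vilsmeier–Haack formylation goes para to one methoxy group and ortho to the other (next to iodine) rather than between the two methoxy groups, as is the rule for 5-halo-1,3-dimethoxybenzenes.

Step 6
Reactants: 12 2-iodo-4,6-dimethoxybenzaldehyde
Product: 14 2-hydroxy-6-iodo-4-methoxybenzaldehyde, via dichloroboryl ether 13 (not isolated)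
Conditions: BCl3 (1.2 equiv), CH2Cl2, −78 to 0 °C; then water
Reagents that add atoms: none
Why: Chelation-controlled ether cleavage, in which BCl3 is held between the formyl oxygen and the ortho methoxy oxygen, directs chloride to that methyl group only, so the para methoxy group (the future 5-OMe) stays.

Step 7
Reactants: 14 2-hydroxy-6-iodo-4-methoxybenzaldehyde
Product: 15 2-iodo-4-methoxy-6-(methoxymethoxy)benzaldehyde
Conditions: NaH (1.2 equiv), MOMCl (1.2 equiv), DMF, 0 °C
Reagents that add atoms: chloromethyl methyl ether (MOMCl), COCCl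
Why: Williamson-type O-alkylation blocks the phenoxide, which would otherwise be alkylated by the bromide in step 9, with the same group that is used on ring B.

Step 8
Reactants: 15 2-iodo-4-methoxy-6-(methoxymethoxy)benzaldehyde
Product: 16 2-[2-iodo-4-methoxy-6-(methoxymethoxy)phenyl]-1,3-dioxolane
Conditions: Me3SiOCH2CH2OSiMe3 (1.5 equiv), Me3SiOTf (2 mol%), CH2Cl2, −78 °C; pyridine quench
Reagents that add atoms: 1,2-bis(trimethylsilyloxy)ethane, C[Si](C)(C)OCCO[Si](C)(C)C
Why: Aprotic silyl-transfer acetalisation (Noyori conditions), driven by formation of the Si–O–Si bond, masks the aldehyde, which would otherwise divert the norbornyl-palladium stage of step 9 through acyl C–H activation to an indanone.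

Step 9
Reactants: 9 (2R)-3-bromo-2-[2,4-bis(methoxymethoxy)-3-(3-methylbut-2-en-1-yl)phenyl]propan-1-ol; 16 2-[2-iodo-4-methoxy-6-(methoxymethoxy)phenyl]-1,3-dioxolane
Product: 17 (3R)-3-[2,4-bis(methoxymethoxy)-3-(3-methylbut-2-en-1-yl)phenyl]-8-(1,3-dioxolan-2-yl)-5-methoxy-7-(methoxymethoxy)-3,4-dihydro-2H-chromene
Conditions: Pd(OAc)2 (10 mol%), XPhos (20 mol%), norbornene (2 equiv), Cs2CO3 (3 equiv), 9 (1.3 equiv), 1,4-dioxane, 100 °C
Reagents that add atoms: none
Why: Proposed new method: zerovalent palladium inserts into the C8a–I bond of 16, norbornene insertion and carbonate-assisted palladation of the neighbouring C4a–H give an aryl–norbornyl palladacycle, this takes up the CH2Br carbon of 9 by SN2-type oxidative addition to tetravalent palladium and forms C4–C4a by reductive elimination, norbornene leaves by β-carbon elimination because C8a is now flanked by the C8 dioxolanyl group and the new C4a alkyl group, and the pendant alkoxide binds the divalent arylpalladium centre and forms O1–C8a by reductive elimination. The closest known reaction types are the palladium/norbornene annulations of aryl iodides with epoxides to 2,3-dihydrobenzofurans and with bromoalkylamines to tetrahydroquinolines, together with the palladium-catalysed cyclisation of 3-(2-halophenyl)propan-1-ols to chromans; new is the union of ortho-alkylation by a γ-bromo alcohol with ipso C–O closure to a chroman. Ring C closes by C–O reductive elimination from a seven-membered arylpalladium alkoxide chelate, which gives the six-membered dihydropyran. No stereocentre is made: C3 lies one carbon away from both reacting atoms, so the R configuration of 9 is carried into 17. Site selectivity is secured by the substrate, since C4a–H is the only C–H next to the C–I bond, and the order carbon first, oxygen second follows because norbornene insertion outruns intermolecular etherification and only the palladacycle reacts with alkyl bromides. The step further needs C–O elimination to outrun β-hydride loss from the alkoxide and palladation of C6'–H of ring B, and alkylation to outrun closure of 9 to oxetane 7, which the bulky electron-rich biarylphosphine and the weak, poorly soluble base are chosen to secure.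

Step 10
Reactants: 17 (3R)-3-[2,4-bis(methoxymethoxy)-3-(3-methylbut-2-en-1-yl)phenyl]-8-(1,3-dioxolan-2-yl)-5-methoxy-7-(methoxymethoxy)-3,4-dihydro-2H-chromene
Product: 18 (3R)-3-[2,4-dihydroxy-3-(3-methylbut-2-en-1-yl)phenyl]-7-hydroxy-5-methoxy-3,4-dihydro-2H-chromene-8-carbaldehyde
Conditions: 2 M aq HCl, MeOH–THF, 40 °C
Reagents that add atoms: water, O
Why: Acid-catalysed acetal hydrolysis removes the three MOM groups and the dioxolane in one operation, dilute acid at mild temperature should leave the prenyl alkene uncyclised, and C3 carries no acidic hydrogen and is untouched.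

Compound list
1 | 4-bromoresorcinol (4-bromobenzene-1,3-diol) | Oc1ccc(Br)c(O)c1 | starting material
2 | 1-bromo-2,4-bis(methoxymethoxy)benzene | COCOc1ccc(Br)c(OCOC)c1 | intermediate
3 | 3-bromooxetane | BrC1COC1 | starting material
4 | 3-[2,4-bis(methoxymethoxy)phenyl]oxetane | COCOc1ccc(C2COC2)c(OCOC)c1 | intermediate
5 | prenyl bromide (1-bromo-3-methylbut-2-ene) | CC(C)=CCBr | starting material
6 | [2,6-bis(methoxymethoxy)-3-(oxetan-3-yl)phenyl]lithium | COCOc1ccc(C2COC2)c(OCOC)c1[Li] | intermediate
7 | 3-[2,4-bis(methoxymethoxy)-3-(3-methylbut-2-en-1-yl)phenyl]oxetane | COCOc1ccc(C2COC2)c(OCOC)c1CC=C(C)C | intermediate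
8 | {(2R)-3-bromo-2-[2,4-bis(methoxymethoxy)-3-(3-methylbut-2-en-1-yl)phenyl]propoxy}trimethylsilane | BrC[C@H](c1ccc(OCOC)c(CC=C(C)C)c1OCOC)CO[Si](C)(C)C | intermediate
9 | (2R)-3-bromo-2-[2,4-bis(methoxymethoxy)-3-(3-methylbut-2-en-1-yl)phenyl]propan-1-ol | BrC[C@H](c1ccc(OCOC)c(CC=C(C)C)c1OCOC)CO | intermediate
10 | 1-iodo-3,5-dimethoxybenzene | COc1cc(I)cc(OC)c1 | starting material
11 | (2-iodo-4,6-dimethoxybenzylidene)dimethylammonium dichlorophosphate | COc1cc(I)c(C=[N+](C)C)c(OC)c1.[O-]P(=O)(Cl)Cl | intermediate
12 | 2-iodo-4,6-dimethoxybenzaldehyde | COc1cc(I)c(C=O)c(OC)c1 | intermediate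
13 | 2-formyl-3-iodo-5-methoxyphenyl dichloroborinate (boron chelated by the formyl oxygen) | COc1cc(I)c(C=O)c(OB(Cl)Cl)c1 | intermediate
14 | 2-hydroxy-6-iodo-4-methoxybenzaldehyde | COc1cc(I)c(C=O)c(O)c1 | intermediate
15 | 2-iodo-4-methoxy-6-(methoxymethoxy)benzaldehyde | COCOc1cc(OC)cc(I)c1C=O | intermediate
16 | 2-[2-iodo-4-methoxy-6-(methoxymethoxy)phenyl]-1,3-dioxolane | COCOc1cc(OC)cc(I)c1C1OCCO1 | intermediate
17 | (3R)-3-[2,4-bis(methoxymethoxy)-3-(3-methylbut-2-en-1-yl)phenyl]-8-(1,3-dioxolan-2-yl)-5-methoxy-7-(methoxymethoxy)-3,4-dihydro-2H-chromene | COc1cc(OCOC)c(C3OCCO3)c2c1C[C@H](c1ccc(OCOC)c(CC=C(C)C)c1OCOC)CO2 | intermediate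
18 | (3R)-3-[2,4-dihydroxy-3-(3-methylbut-2-en-1-yl)phenyl]-7-hydroxy-5-methoxy-3,4-dihydro-2H-chromene-8-carbaldehyde (CNP0399843.1) | COc1cc(O)c(C=O)c2c1C[C@H](c1ccc(O)c(CC=C(C)C)c1O)CO2 | target

Total step count: 10. Longest linear sequence: 6 steps (1–4, 9, 10; the branch 5–8, 9, 10 is equally long).

Steps most likely to fail

Step 9 (proposed method).
- **What may go wrong:** Palladation of C4a–H beside the 5-methoxy group may be slow. Compound 9 may be consumed by base-induced ring closure to the oxetane or by dehydrobromination. The palladium alkoxide may undergo β-hydride elimination, or ring B may be palladated in place of C–O bond formation.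
- **Fallback:** It uses known chemistry, makes the bonds one at a time, sets out from 16 and 9 and comes back at 17.
- Iodide 16 is hydroxylated (Pd2(dba)3, t-BuXPhos, KOH, dioxane–water, 100 °C) to 2-(1,3-dioxolan-2-yl)-5-methoxy-3-(methoxymethoxy)phenol F1.
- Mitsunobu etherification of this phenol with alcohol 9 (PPh3, DIAD, toluene, 0 °C to rt) gives the (2R)-3-bromo-2-arylpropyl aryl ether F2, with C3 untouched.
- A palladium-catalysed ring-forming aromatic C–H alkylation of the unactivated primary bromide (Pd(PPh3)4, K3PO4, dioxane, 100–130 °C) closes C4–C4a at the only free position ortho to the ether oxygen and gives 17.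

Step 4.
- **What may go wrong:** The two enantiotopic CH2 groups may be told apart poorly, because the ortho OMOM group crowds the oxetane and competes for the hydrogen-bond donor. MOM acetals may be attacked by the silyl bromide if a higher temperature is needed.
- **Fallback:** It replaces asymmetric catalysis by resolution, sets out from 7 and comes back at 9.
- Oxetane 7 is opened without a chiral catalyst (Me3SiBr, CH2Cl2, −78 °C) to the racemic bromo silyl ether F3. This is methanolysed to the racemic 3-bromo-2-arylpropan-1-ol F4.
- A lipase is chosen by screening for faster acylation of the S alcohol (Burkholderia cepacia lipase or Candida antarctica lipase B, vinyl acetate, t-BuOMe, 0–25 °C) and is run past half conversion. It should convert the S enantiomer into the (2S)-3-bromo-2-arylpropyl acetate F5 and leave (R)-9, which is separated by chromatography.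

Step 2.
- **What may go wrong:** Protodehalogenation and homocoupling of the electron-rich, ortho-substituted aryl bromide may outrun capture of the oxetanyl radical.
- **Fallback:** It builds the oxetane ring instead of coupling it, sets out from 2 and comes back at 4.
- Palladium-catalysed α-arylation of diethyl malonate with 2 (Pd2(dba)3, P(t-Bu)3·HBF4, K3PO4, toluene, 80 °C) gives diethyl 2-[2,4-bis(methoxymethoxy)phenyl]malonate F6.
- LiAlH4 in THF at 0 °C gives 2-[2,4-bis(methoxymethoxy)phenyl]propane-1,3-diol F7.
- One-pot treatment with n-BuLi (1 equiv), TsCl (1 equiv) and again n-BuLi (1 equiv) in THF, 0 to 60 °C, passes through the racemic monotosylate F8. This closes by intramolecular Williamson etherification to 4.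

Further compounds
F1 | step 9 | 2-(1,3-dioxolan-2-yl)-5-methoxy-3-(methoxymethoxy)phenol | COCOc1cc(OC)cc(O)c1C1OCCO1
F2 | step 9 | 2-[2-{(2R)-3-bromo-2-[2,4-bis(methoxymethoxy)-3-(3-methylbut-2-en-1-yl)phenyl]propoxy}-4-methoxy-6-(methoxymethoxy)phenyl]-1,3-dioxolane | BrC[C@H](c1ccc(OCOC)c(CC=C(C)C)c1OCOC)COc1cc(OC)cc(OCOC)c1C1OCCO1
F3 | step 4 | racemic {3-bromo-2-[2,4-bis(methoxymethoxy)-3-(3-methylbut-2-en-1-yl)phenyl]propoxy}trimethylsilane | BrCC(c1ccc(OCOC)c(CC=C(C)C)c1OCOC)CO[Si](C)(C)C
F4 | step 4 | racemic 3-bromo-2-[2,4-bis(methoxymethoxy)-3-(3-methylbut-2-en-1-yl)phenyl]propan-1-ol | BrCC(c1ccc(OCOC)c(CC=C(C)C)c1OCOC)CO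
F5 | step 4 | (2S)-3-bromo-2-[2,4-bis(methoxymethoxy)-3-(3-methylbut-2-en-1-yl)phenyl]propyl acetate | BrC[C@@H](c1ccc(OCOC)c(CC=C(C)C)c1OCOC)COC(C)=O
F6 | step 2 | diethyl 2-[2,4-bis(methoxymethoxy)phenyl]malonate | CCOC(=O)C(C(=O)OCC)c1ccc(OCOC)cc1OCOC
F7 | step 2 | 2-[2,4-bis(methoxymethoxy)phenyl]propane-1,3-diol | OCC(CO)c1ccc(OCOC)cc1OCOC
F8 | step 2 | racemic 2-[2,4-bis(methoxymethoxy)phenyl]-3-hydroxypropyl 4-methylbenzenesulfonate | Cc1ccc(cc1)S(=O)(=O)OCC(CO)c1ccc(OCOC)cc1OCOC
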